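**Retrosynthetic overview** (target atoms in longipinane numbering)
1. Both esters go on at the end: the C9 senecioate by acylation, the C7 tiglate by an Evans–Tishchenko reaction. The cyclohexenone (C1–C2–C3–C4–C11 with C5 or C10) is closed late by aldol condensation of a cis-1,3-diacetylcyclobutane.
2. The C7 and C9 oxygens both derive from the C9 ketone of a bicyclo[4.1.1]octan-2-one: enone formation, asymmetric β-borylation/oxidation (C7), then anti-selective Evans–Tishchenko reduction (C9).
3. The seven-membered ring (C4–C5–C6–C7–C8–C9–C10) is grown from the five-membered keto-bridge ring (C4–C5–C6–C9–C10) of a bicyclo[2.1.1]hexan-2-ol, by inserting the two vinyl carbons C8 and C7 between C9 and C6.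
4. Enabling feature: the C9–C6 bond joins the carbinol carbon to the gem-dimethyl carbon inside the strained bicycle. Alkoxy-radical β-scission there gives a tertiary radical at C6, held cis-1,3 on the cyclobutane (C4/C5/C10/C11) to the unmasked vinyl ketone, onto which it re-closes 7-endo.
5. Ring order: cyclobutane together with the five-membered bridge ring (crossed [2+2] photocycloaddition of an acyclic 1,5-dien-3-one), then the seven-membered ring (two-carbon expansion), then the cyclohexenone (aldol).

Key step: step 8

Remark on numbering: target atoms are cited in longipinane numbering (C1 ketone, C2=C3, C6 = CMe2, C7 = tiglate carbon, C9 = senecioate carbon, C10 = quaternary methyl carbon); intermediates are named by their own bicyclic numbering.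
Remark on stereochemistry: 9 is expected as a mixture of exo/endo epimers at its two acetyl-bearing carbons; 9, 10, 12–17, 19 and 20 are drawn exo,exo, and any endo epimers are carried along because both centres are epimerisable again in 20 and are fixed only when the bridged enone closes in step 13.

Step 1
Reactants: 1 mesityl oxide
Product: 2 (E)-2-methyl-4-oxopent-2-enal
Conditions: SeO2 (1.1 equiv), 1,4-dioxane/H2O, reflux
Reagents that add atoms: selenium dioxide, O=[Se]=O
Why: Riley-type allylic oxidation (ene reaction then [2,3]-sigmatropic shift) should oxidise the methyl group trans to the acetyl group and give the (E)-enal; no stereocentre is formed.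

Step 2
Reactants: 2 (E)-2-methyl-4-oxopent-2-enal; 3 prenyl bromide
Product: 5 (E)-5-hydroxy-4,6,6-trimethylocta-3,7-dien-2-one (racemic), via prenylzinc bromide 4 (not isolated)
Conditions: Zn dust, THF/sat. aq NH4Cl, 0 °C → rt
Reagents that add atoms: none
Why: Barbier allylation in which the prenylzinc species adds through its γ-carbon (SE2′) and only to the aldehyde, which builds the gem-dimethyl quaternary carbon; the new carbinol centre is racemic and is removed in step 3.

Step 3
Reactants: 5 (E)-5-hydroxy-4,6,6-trimethylocta-3,7-dien-2-one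
Product: 6 (E)-4,6,6-trimethylocta-3,7-diene-2,5-dione
Conditions: Dess–Martin periodinane, NaHCO3, CH2Cl2, 0 °C → rt
Reagents that add atoms: none
Why: Dess–Martin oxidation of a hindered secondary allylic alcohol under buffered, non-enolising conditions; no stereocentre remains.

Step 4
Reactants: 6 (E)-4,6,6-trimethylocta-3,7-diene-2,5-dione; 7 methyl vinyl ketone
Product: 8 (3E,7E)-4,6,6-trimethyldeca-3,7-diene-2,5,9-trione
Conditions: Hoveyda–Grubbs II catalyst (5 mol %), 7 (5 equiv), CH2Cl2, 40 °C
Reagents that add atoms: none
Why: Olefin cross-metathesis of the only metathesis-active alkene (the monosubstituted vinyl group; the trisubstituted enedione alkene is inert) with an electron-poor partner should give the (E)-enone, excess 7 suppressing homodimerisation.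

Step 5
Reactants: 8 (3E,7E)-4,6,6-trimethyldeca-3,7-diene-2,5,9-trione
Product: 9 5,6-diacetyl-1,3,3-trimethylbicyclo[2.1.1]hexan-2-one (drawn with both acetyl groups anti to the C2–C3 bridge)
Conditions: hν (365 nm), thioxanthone (10 mol %), degassed MeCN (0.01 M), rt
Reagents that add atoms: none
Why: Crossed intramolecular enone–alkene [2+2] photocycloaddition of a 1,5-hexadien-3-one, in which the triplet enedione closes first to the five-membered ring (rule of five) and then to the cyclobutane; the two-carbon keto bridge fixes the 1,3-cis relation of the bridgeheads (future C10 and C5), while the acetyl-bearing carbons stay epimerisable.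

Step 6
Reactants: 9 5,6-diacetyl-1,3,3-trimethylbicyclo[2.1.1]hexan-2-one
Product: 10 1,3,3-trimethyl-5,6-bis(2-methyl-1,3-dioxolan-2-yl)bicyclo[2.1.1]hexan-2-one
Conditions: (TMSOCH2)2, TMSOTf (cat.), CH2Cl2, −78 → −20 °C
Reagents that add atoms: 1,2-bis(trimethylsilyloxy)ethane, C[Si](C)(C)OCCO[Si](C)(C)C
Why: TMSOTf-catalysed ketalisation at low temperature protects the two methyl ketones while the ring ketone, flanked by two fully substituted carbons, stays free; the ketals also remove radical-stabilising acyl groups from the cyclobutane before step 8.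

Step 7
Reactants: 10 bis-ketal ketone; 11 vinylmagnesium bromide
Product: 12 1,3,3-trimethyl-5,6-bis(2-methyl-1,3-dioxolan-2-yl)-2-vinylbicyclo[2.1.1]hexan-2-ol (racemic at C2)
Conditions: 11 (3 equiv), LaCl3·2LiCl, THF, 0 °C → rt; aq NH4Cl
Reagents that add atoms: none
Why: Lewis-acid-assisted 1,2-addition of a vinyl Grignard reagent to a strained, non-enolisable ketone; the carbinol carbon becomes a carbonyl again in step 8, so its configuration is irrelevant.

Step 8
Reactants: 12 2-vinylbicyclo[2.1.1]hexan-2-ol
Product: 14 1,5,5-trimethyl-7,8-bis(2-methyl-1,3-dioxolan-2-yl)bicyclo[4.1.1]octan-2-one, via ring-opened tertiary radical 13 (not isolated)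
Conditions: [Ir(dF(CF3)ppy)2(5,5′-d(CF3)bpy)]PF6 (2 mol %), Bu4N[(BuO)2PO2] (20 mol %), PhCF3 (0.01 M), blue LEDs, rt
Reagents that add atoms: none
Why: Proton-coupled electron transfer from the tertiary O–H to the excited iridium(III) oxidant and the phosphate base should give the alkoxy radical, whose β-scission cleaves the strained C2–C3 bond (carbinol carbon to gem-dimethyl carbon) and releases a vinyl ketone and the tertiary radical 13, held cis-1,3 to it on the cyclobutane; 13 adds to the terminal enone carbon, and the α-keto radical is reduced by iridium(II) and protonated, so the net change is a redox-neutral isomerisation in which the five-membered ring grows by the two vinyl carbons. The closest known reaction type is the photocatalytic (proton-coupled electron transfer) ring expansion of 1-alkenylcycloalkanols from n to n+2 by alkoxy-radical β-scission and endo radical recombination. The seven-membered ring closes by a 7-endo-trig Giese-type radical addition, and the cyclobutane is not touched. No new stereocentre is formed, because the new bond joins a CH2 terminus to the gem-dimethyl carbon and the cis-1,3 ring fusion is inherited from the bicyclic precursor. The step needs β-scission toward the gem-dimethyl carbon and not toward the bridgehead, and ring closure faster than opening of the cyclobutylcarbinyl radical or its reduction; the first should be favoured by the unstrained tertiary radical and the weaker bond between two fully substituted carbons, the second by the cis-1,3 geometry, the gem-dimethyl effect, the electron-poor acceptor and the ketal (not acyl) substituents on the four-membered ring.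

Step 9
Reactants: 14 bicyclo[4.1.1]octan-2-one
Product: 15 1,5,5-trimethyl-7,8-bis(2-methyl-1,3-dioxolan-2-yl)bicyclo[4.1.1]oct-3-en-2-one
Conditions: IBX, 4-methoxypyridine N-oxide, DMSO, rt → 40 °C
Reagents that add atoms: none
Why: IBX dehydrogenation through the only possible enol (toward C3, the other α-carbon being quaternary) should give the conjugated enone; no stereocentre is formed.

Step 10
Reactants: 15 bicyclo[4.1.1]oct-3-en-2-one
Product: 17 (4R)-4-hydroxy-1,5,5-trimethyl-7,8-bis(2-methyl-1,3-dioxolan-2-yl)bicyclo[4.1.1]octan-2-one, via β-boryl ketone 16 (not isolated)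
Conditions: CuCl (5 mol %), Josiphos-type bisphosphine (6 mol %, enantiomer selected for the 4R product), NaOt-Bu (10 mol %), B2pin2, MeOH, THF, rt; then NaBO3·4H2O, THF/H2O, rt
Reagents that add atoms: bis(pinacolato)diboron, CC1(C)OB(OC1(C)C)B1OC(C)(C)C(C)(C)O1 (boron in 16); sodium perborate, [Na+].[O-]OB=O (oxygen in 17)
Why: Copper(I)-catalysed asymmetric conjugate borylation of a cyclic enone followed by stereoretentive C–B oxidation; the chiral ligand differentiates the enantiotopic faces of the meso enone and so sets C4 (future C7) and the absolute configuration of the series.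

Step 11
Reactants: 17 (4R)-β-hydroxy ketone; 18 tiglic aldehyde
Product: 19 (2R,4R)-2-hydroxy-1,5,5-trimethyl-7,8-bis(2-methyl-1,3-dioxolan-2-yl)bicyclo[4.1.1]octan-4-yl (E)-2-methylbut-2-enoate
Conditions: SmI2 (30 mol %), 18 (6 equiv), THF, −10 °C
Reagents that add atoms: none
Why: Evans–Tishchenko reduction, in which the samarium-bound hemiacetal of 18 on the C4 oxygen delivers hydride intramolecularly to the C2 ketone; this should give the 2,4-anti diol monoester with the tiglate on the original hydroxyl and the new C2 carbinol (future C9) anti to it.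

Step 12
Reactants: 19 hydroxy tiglate bis-ketal
Product: 20 (2R,4R)-7,8-diacetyl-2-hydroxy-1,5,5-trimethylbicyclo[4.1.1]octan-4-yl (E)-2-methylbut-2-enoate
Conditions: PPTS, acetone/H2O, 50 °C
Reagents that add atoms: water, O
Why: Mild acid-catalysed ketal hydrolysis that the ester, the secondary alcohol and the cyclobutane should survive; the acetyl-bearing carbons become epimerisable again.

Step 13
Reactants: 20 diacetyl hydroxy tiglate
Product: 21 (4R,5S,7R,9R,10R,11R)-9-hydroxy-7-tigloyloxylongipin-2-en-1-one
Conditions: 9-amino-9-deoxy-epi-quinine (20 mol %), TFA (40 mol %), toluene, 4 Å MS, 50 °C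
Reagents that add atoms: none
Why: Primary-amine-catalysed intramolecular aldol condensation of a 1,5-diketone (the enamine of one methyl ketone adds 6-enolexo to the other carbonyl, then dehydration), the reaction type used for catalytic desymmetrisation of heptane-2,6-diones; closure is possible only from the cis-diacetyl isomer, which fixes the ring-fusion centres C4 and C11, the chiral amine selects which acetyl group becomes the enone carbonyl, and removal of water drives formation of the strained bicyclo[3.1.1]heptenone.

Step 14
Reactants: 21 hydroxy enone; 22 3-methylbut-2-enoyl chloride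
Product: 23 (4R,5S,7R,9R,10R,11R)-9-senecioyloxy-7-tigloyloxylongipin-2-en-1-one (target)
Conditions: pyridine, DMAP (cat.), CH2Cl2, 0 °C → rt
Reagents that add atoms: none
Why: DMAP-catalysed acylation of the hindered secondary alcohol with the acid chloride in pyridine at low temperature, conditions that should avoid deconjugation of the senecioyl group; no stereocentre is touched.

**Compound list**
1 | mesityl oxide (4-methylpent-3-en-2-one) | CC(=O)C=C(C)C | starting material
2 | (E)-2-methyl-4-oxopent-2-enal | CC(=O)/C=C(\C)C=O | intermediate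
3 | prenyl bromide (1-bromo-3-methylbut-2-ene) | CC(C)=CCBr | starting material
4 | prenylzinc bromide | CC(C)=CC[Zn]Br | intermediate (not isolated)
5 | (E)-5-hydroxy-4,6,6-trimethylocta-3,7-dien-2-one (racemic) | CC(=O)/C=C(\C)C(O)C(C)(C)C=C | intermediate
6 | (E)-4,6,6-trimethylocta-3,7-diene-2,5-dione | CC(=O)/C=C(\C)C(=O)C(C)(C)C=C | intermediate
7 | methyl vinyl ketone (but-3-en-2-one) | CC(=O)C=C | starting material
8 | (3E,7E)-4,6,6-trimethyldeca-3,7-diene-2,5,9-trione | CC(=O)/C=C(\C)C(=O)C(C)(C)/C=C/C(C)=O | intermediate
9 | 5,6-diacetyl-1,3,3-trimethylbicyclo[2.1.1]hexan-2-one (meso; both acetyl groups anti to the C2–C3 bridge; expected with endo-acetyl epimers) | O=C1[C@@]2(C)[C@H](C(C)=O)[C@H]([C@@H]2C(C)=O)C1(C)C | intermediate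
10 | 1,3,3-trimethyl-5,6-bis(2-methyl-1,3-dioxolan-2-yl)bicyclo[2.1.1]hexan-2-one (meso, exo,exo) | O=C1[C@@]2(C)[C@H](C3(C)OCCO3)[C@H]([C@@H]2C4(C)OCCO4)C1(C)C | intermediate
11 | vinylmagnesium bromide | C=C[Mg]Br | starting material
12 | 1,3,3-trimethyl-5,6-bis(2-methyl-1,3-dioxolan-2-yl)-2-vinylbicyclo[2.1.1]hexan-2-ol (racemic at C2) | C=CC1(O)[C@@]2(C)[C@H](C3(C)OCCO3)[C@H]([C@@H]2C4(C)OCCO4)C1(C)C | intermediate
13 | 2-[cis-3-acryloyl-3-methyl-2,4-bis(2-methyl-1,3-dioxolan-2-yl)cyclobutyl]propan-2-yl radical | C=CC(=O)[C@@]1(C)[C@H](C2(C)OCCO2)[C@H]([C@@H]1C3(C)OCCO3)[C](C)C | intermediate (not isolated)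
14 | 1,5,5-trimethyl-7,8-bis(2-methyl-1,3-dioxolan-2-yl)bicyclo[4.1.1]octan-2-one (meso; ketal groups anti to the four-carbon bridge) | C1CC(=O)[C@@]2(C)[C@H](C3(C)OCCO3)[C@H]([C@@H]2C4(C)OCCO4)C1(C)C | intermediate
15 | 1,5,5-trimethyl-7,8-bis(2-methyl-1,3-dioxolan-2-yl)bicyclo[4.1.1]oct-3-en-2-one (meso) | C1=CC(=O)[C@@]2(C)[C@H](C3(C)OCCO3)[C@H]([C@@H]2C4(C)OCCO4)C1(C)C | intermediate
16 | (4R)-1,5,5-trimethyl-7,8-bis(2-methyl-1,3-dioxolan-2-yl)-4-(4,4,5,5-tetramethyl-1,3,2-dioxaborolan-2-yl)bicyclo[4.1.1]octan-2-one | B1(OC(C)(C)C(C)(C)O1)[C@@H]2CC(=O)[C@@]3(C)[C@H](C4(C)OCCO4)[C@H]([C@@H]3C5(C)OCCO5)C2(C)C | intermediate (not isolated)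
17 | (4R)-4-hydroxy-1,5,5-trimethyl-7,8-bis(2-methyl-1,3-dioxolan-2-yl)bicyclo[4.1.1]octan-2-one | O[C@@H]1CC(=O)[C@@]2(C)[C@H](C3(C)OCCO3)[C@H]([C@@H]2C4(C)OCCO4)C1(C)C | intermediate
18 | tiglic aldehyde ((E)-2-methylbut-2-enal) | C/C=C(\C)C=O | starting material
19 | (2R,4R)-2-hydroxy-1,5,5-trimethyl-7,8-bis(2-methyl-1,3-dioxolan-2-yl)bicyclo[4.1.1]octan-4-yl (E)-2-methylbut-2-enoate (2,4-anti) | C/C=C(\C)C(=O)O[C@@H]1C[C@@H](O)[C@@]2(C)[C@H](C3(C)OCCO3)[C@H]([C@@H]2C4(C)OCCO4)C1(C)C | intermediate
20 | (2R,4R)-7,8-diacetyl-2-hydroxy-1,5,5-trimethylbicyclo[4.1.1]octan-4-yl (E)-2-methylbut-2-enoate (acetyl groups anti to the four-carbon bridge) | C/C=C(\C)C(=O)O[C@@H]1C[C@@H](O)[C@@]2(C)[C@H](C(C)=O)[C@H]([C@@H]2C(C)=O)C1(C)C | intermediate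
21 | (4R,5S,7R,9R,10R,11R)-9-hydroxy-7-tigloyloxylongipin-2-en-1-one | C/C=C(\C)C(=O)O[C@@H]1C[C@@H](O)[C@@]2(C)[C@@H]3C(=O)C=C(C)[C@H]2[C@@H]3C1(C)C | intermediate
22 | 3-methylbut-2-enoyl chloride (senecioyl chloride) | CC(C)=CC(Cl)=O | starting material
23 | (4R,5S,7R,9R,10R,11R)-9-senecioyloxy-7-tigloyloxylongipin-2-en-1-one | C/C=C(\C)C(=O)O[C@@H]1C[C@@H](OC(=O)C=C(C)C)[C@@]2(C)[C@@H]3C(=O)C=C(C)[C@H]2[C@@H]3C1(C)C | target

**Total step count:** 14. **Longest linear sequence:** 14 steps (all other components are commercial).

**Steps most likely to fail**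

Step 8. The tertiary radical is a cyclobutylcarbinyl radical and may open the four-membered ring before it closes. β-Scission may instead break the bridgehead bond, which would place the ketone next to the gem-dimethyl carbon. The radical may also be reduced before ring closure. The fallback inserts the two carbons one at a time by polar chemistry. It sets out from ketone 10: organoaluminium-promoted homologation with diazomethane (Me3Al, CH2Cl2, −78 °C), with migration of the fully substituted acyclic carbon, should give 1,4,4-trimethyl-6,7-bis(2-methyl-1,3-dioxolan-2-yl)bicyclo[3.1.1]heptan-2-one F1. A second homologation of F1 under the same conditions, now with migration of the unhindered CH2 group, comes back to the route at ketone 14.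

Step 13. Closure to the strained bicyclo[3.1.1]heptenone is reversible and may stall before dehydration, and weak discrimination between the two diastereotopic acetyl groups would give the diastereomeric enone. The fallback closes the ring under kinetic, reagent-controlled conditions. It sets out from 20, which is first acylated with 22 (pyridine, DMAP) to (2R,4R)-7,8-diacetyl-1,5,5-trimethyl-4-[(E)-2-methylbut-2-enoyloxy]bicyclo[4.1.1]octan-2-yl 3-methylbut-2-enoate F2. A diisopinocampheylboron enolate is then generated at one acetyl methyl group (Ipc2BOTf, i-Pr2NEt, CH2Cl2, −78 °C) and adds intramolecularly to the other acetyl carbonyl; oxidative work-up should give the bridged aldol 3-hydroxy-9-senecioyloxy-7-tigloyloxylongipinan-1-one F3. Dehydration of the tertiary alcohol of F3 with the Burgess reagent comes back to the route at the target 23.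

Step 5. The excited enedione may lose its energy by E/Z isomerisation, the β,γ-unsaturated ketone may undergo a 1,3-acyl shift, and addition to the electron-poor enone partner may be slow. The fallback uses an electron-neutral alkene partner and moves the protection forward. It sets out from 6: cross-metathesis with 2-methyl-2-vinyl-1,3-dioxolane in place of 7 should give (3E,7E)-4,6,6-trimethyl-8-(2-methyl-1,3-dioxolan-2-yl)octa-3,7-diene-2,5-dione F4. Irradiation of F4 as in step 5 should give 5-acetyl-1,3,3-trimethyl-6-(2-methyl-1,3-dioxolan-2-yl)bicyclo[2.1.1]hexan-2-one F5 (racemic), and ketalisation of its remaining acetyl group as in step 6 comes back to the route at 10.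

Further compounds
F1 | step 8 | 1,4,4-trimethyl-6,7-bis(2-methyl-1,3-dioxolan-2-yl)bicyclo[3.1.1]heptan-2-one | C1C(=O)[C@@]2(C)[C@H](C3(C)OCCO3)[C@H]([C@@H]2C4(C)OCCO4)C1(C)C
F2 | step 13 | (2R,4R)-7,8-diacetyl-1,5,5-trimethyl-4-[(E)-2-methylbut-2-enoyloxy]bicyclo[4.1.1]octan-2-yl 3-methylbut-2-enoate | C/C=C(\C)C(=O)O[C@@H]1C[C@@H](OC(=O)C=C(C)C)[C@@]2(C)[C@H](C(C)=O)[C@H]([C@@H]2C(C)=O)C1(C)C
F3 | step 13 | 3-hydroxy-9-senecioyloxy-7-tigloyloxylongipinan-1-one (bridged aldol, C3 epimers) | C/C=C(\C)C(=O)O[C@@H]1C[C@@H](OC(=O)C=C(C)C)[C@@]2(C)[C@@H]3C(=O)CC(C)(O)[C@H]2[C@@H]3C1(C)C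
F4 | step 5 | (3E,7E)-4,6,6-trimethyl-8-(2-methyl-1,3-dioxolan-2-yl)octa-3,7-diene-2,5-dione | CC(=O)/C=C(\C)C(=O)C(C)(C)/C=C/C1(C)OCCO1
F5 | step 5 | 5-acetyl-1,3,3-trimethyl-6-(2-methyl-1,3-dioxolan-2-yl)bicyclo[2.1.1]hexan-2-one (racemic) | O=C1[C@@]2(C)[C@H](C(C)=O)[C@H]([C@@H]2C3(C)OCCO3)C1(C)C
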